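## Structural features

The target contains two benzene rings and no other ring. Ring A is a 1,3,5-trisubstituted benzene with one hydroxyl and one methoxy group, and ring B is a 5-substituted resorcinol with two free hydroxyls. Each ring is bonded through its remaining meta position to one end of an unbranched, saturated chain of fourteen methylenes, numbered here C1' (on ring A) to C14' (on ring B). There is no stereocentre and no stereogenic double bond, so no stereochemical relationship has to be set or preserved. The sensitive parts are the electron-rich phenolic rings: free, they are acidic and easily oxidized; etherified, the ring CH between two oxygens is open to metalation by strong base and to electrophilic attack. The real difficulty is threefold: the chain has no functional group to direct bond formation, the two halves differ only by one O-methyl group yet must be joined as a cross product, and three hydroxyls must be freed at the end while the fourth oxygen keeps its methyl group. The key step exploits the fact that the central methylenes C6'–C9' map onto the four carbons of a thiophene ring. Its two carbons next to sulfur can be metalated one after the other, so bonds C9'–C10' and C5'–C6' come from two consecutive alkylations with 5-arylpentyl iodides, and the sulfur is removed reductively afterwards.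

## Logic of the disconnections

**17 to 16.** The three O–isopropyl bonds (two on ring B, one on ring A) are added in the retrosynthetic sense. The phenols must be masked through the organolithium and nickel steps. Isopropyl is chosen because it has no benzylic hydrogens, directs ring metalation poorly, is inert to hydrogen-rich nickel, and is cleaved by a different mechanism from methyl. The gain is an aprotic triether, 16. The forward step must ionize secondary O–alkyl bonds and leave the O–CH3 bond of ring A intact.

**16 to 15.** The saturated segment C6'–C9' is converted back into the ring carbons of a 2,5-disubstituted heteroarene, which means adding the C6'–S and C9'–S bonds and removing hydrogen. This places an aromatic handle with two activatable positions in the middle of an otherwise featureless chain. The gain is that 15 can be cut on both sides of the sulfur ring. The forward step must break both C–S bonds and saturate all four carbons without touching aryl ethers or benzene rings.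

**15 to 11, 10 and 6.** The bonds C9'–C10' and C5'–C6' are cut, each between a ring carbon next to sulfur and a chain methylene. These positions of 11 are its most acidic C–H sites and can be metalated one at a time, and both cuts fall five carbons from an arene, so the two electrophiles are the same size and come from one sequence. The gain is large: a diarylalkane with a 14-carbon chain becomes the bulk chemical 11 plus two iodides that differ in a single O-substituent, and cross-selectivity follows from the order of addition. The forward step needs substitution to outrun elimination, the first iodide to be consumed before the second base charge, and the base to choose the C–H next to sulfur over the ether rings. For the last reason 10 is attached first, so the only arene exposed to the alkyllithium carries two bulky isopropoxy groups.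

**10 to 9 and 6 to 5.** The C–I bond is exchanged for a C–Cl bond. A primary chloride is inert to palladium and to the borane, so it can be present when the aryl–alkyl bond is made, whereas the iodide is needed for a fast displacement. The gain is that the five-carbon unit can be bought with its leaving group in place, so no alkyne reduction or alcohol activation is needed. The forward step is a simple halide exchange that must go to completion.

**9 to 8 and 4; 5 to 2 and 4.** The aryl–C14' bond (ring B) and the aryl–C1' bond (ring A) are cut. An sp2–sp3 bond next to an arene is a natural cross-coupling site, the aryl bromides carry the full oxygen pattern, and one batch of 4 serves both halves. The gain is that each half becomes an aryl bromide and a common C5 organoborane. The forward step needs a palladium catalyst that inserts into the aryl C–Br bond but not the alkyl C–Cl bond.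

**4 to 3.** The B–C bond at the chain terminus is cut, and a terminal C=C bond is restored. The alkene 3 is purchasable and already carries the chloride. Because the borane is made once and divided, the two halves together need seven steps instead of the eight of a route through two arylpentynols. The forward step needs anti-Markovnikov addition and a borane that ignores the primary chloride.

**8 to 7 and 2 to 1.** The O–isopropyl bonds are cut. Both bromophenols are purchasable, and 1 already carries the methyl ether, so ring A never has to be desymmetrized. The forward step needs O-alkylation rather than C-alkylation of the phenoxides with a secondary halide.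

## Other disconnections considered

**Alternative 1:** Ring A is opened at the bond between its ester-bearing carbon and its chain-bearing carbon, giving the linear trioxo ester A2. A2 would come from terminal acylation of the trianion of the dioxo ester A4 with the Weinreb amide A3. In the forward key step the C2 methylene of A2 adds to the C7 ketone in an intramolecular aldol reaction, and loss of water with enolization gives the resorcylate A1.
- In its favour: the two ring A oxygens emerge chemically different. The hydroxyl ortho to the ester is hydrogen-bonded and the para hydroxyl is free, so the single O-methylation can be directed by the substrate. On this point the alternative is better than the chosen plan, which buys the differentiation with 1.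
- Against it: A2 can also close by C-acylation or lactonize to a pyranone, so it must be cyclized under carefully chosen conditions. After A1, O-methylation, ester hydrolysis with decarboxylation, and benzyl hydrogenolysis are still needed. The key step builds only ring A, so the whole chain with ring B must already be assembled in A3.
- Comparison: structurally it addresses the oxygen pattern but not the chain or the near-symmetry, which is what the thiophene plan addresses. Mechanistically it relies on reversible carbonyl condensation with several competing closures, against two irreversible displacements. In step economy it is clearly longer.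

**Alternative 2:** Ring B is cut at two bonds into the enone A6 and the malonate A7. In the forward key step the sodium enolate of A7 (NaOMe, MeOH) adds to the β-carbon of A6, and the methyl ketone enolate closes onto a malonate ester to give the dioxocyclohexane carboxylate A5. A5 is then aromatized with decarboxylation and debenzylated.
- In its favour: this is the classical route to 5-alkylresorcinols, with cheap reagents and no organolithium or nickel. The two ring B hydroxyls never need protecting groups, and the last deprotection is a hydrogenolysis that cannot touch the methyl ether. On robustness of the annulation and on chemoselectivity of the final deprotection it is the equal of or better than the chosen plan.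
- Against it: aromatizing the cyclohexanedione needs an oxidant, usually a halogen, in the presence of ring A, a resorcinol diether that is itself readily halogenated. A6 still requires a 15-carbon aldehyde bearing ring A, so the chain problem is untouched. Three operations follow the key step.
- Comparison: the two stereocentres of A5 are irrelevant because they vanish. Polar enolate chemistry replaces organometallic alkylation. The step count is higher than in the chosen plan.

**Alternative 3:** Ring A is cut into the four-carbon cyclobutenone A9 and the two-carbon ynol ether A10. In the forward key step heating opens A9 to a vinylketene, which adds A10 regioselectively. A second ring opening gives a dienylketene, and 6π electrocyclization with tautomerization delivers the phenol A8.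
- In its favour: ring A is formed directly as the mono-methyl ether with its hydroxyl free, the regiochemistry is fixed by the polarity of ketene and ynol ether, and only one hydrogenolysis separates A8 from 17. On differentiation of the ring A oxygens and on the length of the end-game (one step against two) it is better than the chosen plan.
- Against it: A10 is a low-boiling, unstable compound that must be prepared and handled cold. A9 with its long chain needs its own multistep synthesis, in which the chain and ring B must still be joined. The cascade requires prolonged heating in a closed vessel.
- Comparison: structurally it solves ring A but not the chain. Mechanistically it is a reagent-free pericyclic cascade against a polar alkylation. Overall step economy is poorer because everything before A9 is linear.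

Key step: step 8

Remark on the chemistry: five carbons from each iodide plus four from the heteroarene reproduce the fourteen-carbon chain and the oxygen pattern of 6, 10 and 15 maps onto 17 as drawn; compounds 1, 3, 7 and 11 are taken to be purchasable, 9-BBN is used as its commercial THF solution, and 4 is prepared once as a THF solution under argon and divided between the two couplings.

## Route

Step 1
Reactants: 1 3-bromo-5-methoxyphenol
Product: 2 1-bromo-3-isopropoxy-5-methoxybenzene
Conditions: 2-bromopropane, K2CO3, DMF, 60 °C
Reagents that add atoms: 2-bromopropane, CC(C)Br
Why: Williamson ether synthesis; the phenoxide formed by K2CO3 displaces bromide from the secondary halide, and an excess of the halide compensates for loss to elimination.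

Step 2
Reactants: 3 5-chloropent-1-ene
Product: 4 9-(5-chloropentyl)-9-borabicyclo[3.3.1]nonane
Conditions: 9-BBN (0.5 M in THF), THF, 0 °C to rt, argon; solution used as such
Reagents that add atoms: 9-borabicyclo[3.3.1]nonane (9-BBN), B1C2CCCC1CCC2
Why: Hydroboration; the bulky dialkylborane adds its B–H bond across the terminal alkene with boron on the terminal carbon, and the remote primary chloride is inert to the borane. The THF solution of 4 is stable under argon and is divided between steps 3 and 6.

Step 3
Reactants: 2 1-bromo-3-isopropoxy-5-methoxybenzene; 4 9-(5-chloropentyl)-9-borabicyclo[3.3.1]nonane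
Product: 5 1-(5-chloropentyl)-3-isopropoxy-5-methoxybenzene
Conditions: 4 (THF solution, 1.2 equiv), Pd(dppf)Cl2 (cat.), K3PO4 (aq), DMF, 60 °C
Reagents that add atoms: none
Why: B-alkyl Suzuki–Miyaura coupling forms the aryl–C1' bond after the base has activated the borane for alkyl transfer. Zerovalent palladium generated from Pd(dppf)Cl2 inserts into the aryl C–Br bond but not into the unactivated primary C–Cl bond.

Step 4
Reactants: 5 1-(5-chloropentyl)-3-isopropoxy-5-methoxybenzene
Product: 6 1-(5-iodopentyl)-3-isopropoxy-5-methoxybenzene
Conditions: NaI, butanone, reflux
Reagents that add atoms: sodium iodide, [Na+].[I-]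
Why: Finkelstein halide exchange at a primary carbon, driven by precipitation of NaCl.

Step 5
Reactants: 7 5-bromoresorcinol
Product: 8 1-bromo-3,5-diisopropoxybenzene
Conditions: 2-bromopropane (excess), K2CO3, DMF, 70 °C
Reagents that add atoms: 2-bromopropane, CC(C)Br
Why: Double Williamson ether synthesis; in a dipolar aprotic solvent with a carbonate base the resorcinol oxygens are alkylated in preference to ring carbon.

Step 6
Reactants: 8 1-bromo-3,5-diisopropoxybenzene; 4 9-(5-chloropentyl)-9-borabicyclo[3.3.1]nonane
Product: 9 1-(5-chloropentyl)-3,5-diisopropoxybenzene
Conditions: 4 (THF solution, 1.2 equiv), Pd(dppf)Cl2 (cat.), K3PO4 (aq), DMF, 60 °C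
Reagents that add atoms: none
Why: The same B-alkyl Suzuki–Miyaura coupling as in step 3, here forming the aryl–C14' bond with the C–Cl bond untouched.

Step 7
Reactants: 9 1-(5-chloropentyl)-3,5-diisopropoxybenzene
Product: 10 1-(5-iodopentyl)-3,5-diisopropoxybenzene
Conditions: NaI, butanone, reflux
Reagents that add atoms: sodium iodide, [Na+].[I-]
Why: Finkelstein halide exchange, as in step 4.

Step 8
Reactants: 11 thiophene; 10 1-(5-iodopentyl)-3,5-diisopropoxybenzene; 6 1-(5-iodopentyl)-3-isopropoxy-5-methoxybenzene
Product: 15 2-[5-(3-isopropoxy-5-methoxyphenyl)pentyl]-5-[5-(3,5-diisopropoxyphenyl)pentyl]thiophene, via 2-thienyllithium 12 (not isolated), via 2-[5-(3,5-diisopropoxyphenyl)pentyl]thiophene 13 (not isolated), via {5-[5-(3,5-diisopropoxyphenyl)pentyl]thiophen-2-yl}lithium 14 (not isolated)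
Conditions: 11 (1.1 equiv), n-BuLi (1.05 equiv), THF, −78 to 0 °C; 10 (1.0 equiv), DMPU, −78 °C to rt; n-BuLi (1.1 equiv), −78 to −30 °C; 6 (1.2 equiv), −78 °C to rt
Reagents that add atoms: none
Why: n-BuLi removes the most acidic proton of 11, the sp2 C–H next to sulfur, to give 12, which displaces iodide from 10 by SN2 and forms C9'–C10' in 13. Because 13 has one such hydrogen left and the ring hydrogens further from sulfur are far less acidic, the second charge of n-BuLi metalates only C5 to give 14, and SN2 attack of 14 on 6 forms C5'–C6' and delivers 15. The closest known reaction type is lithiation of thiophenes next to sulfur and alkylation with primary alkyl halides, repeated to make 2,5-dialkylthiophenes. No ring is closed and no stereocentre is formed. Cross-selectivity between the two nearly identical halves follows from the order of addition and from making 10 the limiting reagent, so that no iodide remains when the second charge of n-BuLi is added. Substitution is favoured over E2 elimination by the primary iodides, the weakly basic sp2 carbanions and the polar cosolvent DMPU, and iodine–lithium exchange is uphill because a thienyl anion is more stable than a primary alkyl anion. Metalation between the ether oxygens is avoided because the C–H next to sulfur is the kinetically and thermodynamically preferred site at low temperature, and the only arene that meets n-BuLi is ring B of 13, whose CH between two isopropoxy groups is hindered; ring A of 6 meets only the milder 14.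

Step 9
Reactants: 15 2-[5-(3-isopropoxy-5-methoxyphenyl)pentyl]-5-[5-(3,5-diisopropoxyphenyl)pentyl]thiophene
Product: 16 1-[14-(3,5-diisopropoxyphenyl)tetradecyl]-3-isopropoxy-5-methoxybenzene
Conditions: Raney Ni (W-2, excess, ethanol slurry), EtOH, reflux
Reagents that add atoms: none
Why: Raney Ni reductive desulfurization; hydrogen held on the nickel cleaves both C–S bonds and saturates the resulting four-carbon diene, turning the ring carbons into C6'–C9'. Aryl alkyl ethers and benzene rings are not reduced at atmospheric pressure.

Step 10
Reactants: 16 1-[14-(3,5-diisopropoxyphenyl)tetradecyl]-3-isopropoxy-5-methoxybenzene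
Product: 17 5-[14-(3-hydroxy-5-methoxyphenyl)tetradecyl]benzene-1,3-diol
Conditions: BCl3 (1 M in CH2Cl2, excess), CH2Cl2, −78 to 0 °C; then MeOH, H2O
Reagents that add atoms: none
Why: Lewis acid ether cleavage; BCl3 coordinates each ether oxygen and the secondary isopropyl group leaves through an ion-pair path as 2-chloropropane. The methyl group would need direct attack by chloride, which is slow at 0 °C, so the methyl ether of ring A is retained; the aryl borates are hydrolysed on work-up.

## Compound list

1 | 3-bromo-5-methoxyphenol | COc1cc(O)cc(Br)c1 | starting material
2 | 1-bromo-3-isopropoxy-5-methoxybenzene | COc1cc(OC(C)C)cc(Br)c1 | intermediate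
3 | 5-chloropent-1-ene | C=CCCCCl | starting material
4 | 9-(5-chloropentyl)-9-borabicyclo[3.3.1]nonane | ClCCCCCB1C2CCCC1CCC2 | intermediate
5 | 1-(5-chloropentyl)-3-isopropoxy-5-methoxybenzene | COc1cc(OC(C)C)cc(CCCCCCl)c1 | intermediate
6 | 1-(5-iodopentyl)-3-isopropoxy-5-methoxybenzene | COc1cc(OC(C)C)cc(CCCCCI)c1 | intermediate
7 | 5-bromoresorcinol | Oc1cc(O)cc(Br)c1 | starting material
8 | 1-bromo-3,5-diisopropoxybenzene | CC(C)Oc1cc(OC(C)C)cc(Br)c1 | intermediate
9 | 1-(5-chloropentyl)-3,5-diisopropoxybenzene | CC(C)Oc1cc(OC(C)C)cc(CCCCCCl)c1 | intermediate
10 | 1-(5-iodopentyl)-3,5-diisopropoxybenzene | CC(C)Oc1cc(OC(C)C)cc(CCCCCI)c1 | intermediate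
11 | thiophene | c1ccsc1 | starting material
12 | 2-thienyllithium | [Li]c1cccs1 | intermediate (not isolated)
13 | 2-[5-(3,5-diisopropoxyphenyl)pentyl]thiophene | CC(C)Oc1cc(OC(C)C)cc(CCCCCc2cccs2)c1 | intermediate (not isolated)
14 | {5-[5-(3,5-diisopropoxyphenyl)pentyl]thiophen-2-yl}lithium | [Li]c1ccc(CCCCCc2cc(OC(C)C)cc(OC(C)C)c2)s1 | intermediate (not isolated)
15 | 2-[5-(3-isopropoxy-5-methoxyphenyl)pentyl]-5-[5-(3,5-diisopropoxyphenyl)pentyl]thiophene | COc1cc(OC(C)C)cc(CCCCCc2ccc(CCCCCc3cc(OC(C)C)cc(OC(C)C)c3)s2)c1 | intermediate
16 | 1-[14-(3,5-diisopropoxyphenyl)tetradecyl]-3-isopropoxy-5-methoxybenzene | COc1cc(OC(C)C)cc(CCCCCCCCCCCCCCc2cc(OC(C)C)cc(OC(C)C)c2)c1 | intermediate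
17 | 5-[14-(3-hydroxy-5-methoxyphenyl)tetradecyl]benzene-1,3-diol | COc1cc(O)cc(CCCCCCCCCCCCCCc2cc(O)cc(O)c2)c1 | target

## Step count and least certain steps

Total: 10 steps. Longest linear sequence: 6 steps (steps 1, 3, 4, 8, 9, 10; the sequences through steps 5, 6, 7 and from 3 through step 2 are equally long).

**Step 8 (key step).** The most likely failure is loss of stoichiometric control in the single flask. Incomplete first alkylation would leave iodide that undergoes iodine–lithium exchange with the second charge of n-BuLi. Proton transfer between 12 and 13 would give symmetrical double alkylation, and E2 elimination would turn the iodides into terminal alkenes. The fallback replaces carbanion alkylation by palladium-catalysed cross-coupling, in which the order is set by halide reactivity and no strong base is present. It sets out from 10 and 6 and returns at 15. Zinc insertion into 10 (Zn dust, LiCl, THF, 40 °C) gives [5-(3,5-diisopropoxyphenyl)pentyl]zinc iodide F1. Negishi coupling of F1 with commercial 2-bromo-5-chlorothiophene at the C–Br bond (Pd(dppf)Cl2, THF, rt) gives 2-chloro-5-[5-(3,5-diisopropoxyphenyl)pentyl]thiophene F2. Zinc insertion into 6 gives [5-(3-isopropoxy-5-methoxyphenyl)pentyl]zinc iodide F3, and a second Negishi coupling of F2 with F3 at the C–Cl bond, using a more active catalyst (Pd(OAc)2, SPhos, THF, 60 °C), leads to 15.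

**Step 9.** Hydrogenolysis may stop short, leaving sulfur-containing or olefinic material, the substrate may adsorb strongly on the large excess of nickel, and the activity of Raney Ni varies from batch to batch. The fallback uses a sulfur-free four-carbon linchpin, so that plain catalytic hydrogenation replaces desulfurization. It sets out from 10 and 6 and returns at 16. Commercial 1,4-bis(trimethylsilyl)buta-1,3-diyne is mono-desilylated with MeLi·LiBr (THF, 0 °C) and the lithium acetylide is alkylated with 10 (DMPU, rt) to give [9-(3,5-diisopropoxyphenyl)nona-1,3-diyn-1-yl]trimethylsilane F4. A second treatment with MeLi·LiBr followed by 6 gives 1-[14-(3,5-diisopropoxyphenyl)tetradeca-6,8-diyn-1-yl]-3-isopropoxy-5-methoxybenzene F5. Hydrogenation of F5 (H2, Pd/C, EtOAc) saturates both triple bonds and gives 16.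

**Step 10.** Chemoselectivity may erode, with slow cleavage of the methyl ether alongside the isopropyl ethers, and the isopropyl cation equivalent may alkylate the very electron-rich resorcinol rings at carbon. The fallback replaces reagent discrimination by symmetry. It sets out from 16 and returns at 17. Exhaustive dealkylation (BBr3, CH2Cl2, −78 °C to rt) gives 5,5'-(tetradecane-1,14-diyl)bis(benzene-1,3-diol) F6, in which all four hydroxyls are equivalent by symmetry. Mono-O-methylation with a deficit of MeI (K2CO3, acetone, rt) can therefore give only one mono-ether, which is 17, and unreacted F6 is recycled. The price is a statistical ceiling on conversion per pass.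

**Step 3.** Alkyl transfer from boron may be slow, so that reduction of the aryl bromide or β-hydride elimination competes, and the C–Cl handle may be partly lost under warm aqueous base. The fallback builds the side chain through an sp–sp2 coupling. It sets out from 2 and returns at 6, bypassing 5 and step 4. Sonogashira coupling of 2 with pent-4-yn-1-ol (Pd(PPh3)2Cl2, CuI, Et3N, 70 °C) gives 5-(3-isopropoxy-5-methoxyphenyl)pent-4-yn-1-ol F7. Hydrogenation (H2, Pd/C, EtOAc) gives 5-(3-isopropoxy-5-methoxyphenyl)pentan-1-ol F8, and iodination (I2, PPh3, imidazole, CH2Cl2, 0 °C to rt) gives 6.

**Step 6.** This is the same reaction as step 3 on the ring B bromide and shares its risks. The fallback sets out from 8 and returns at 10, bypassing 9 and step 7. Sonogashira coupling of 8 with pent-4-yn-1-ol under the same conditions gives 5-(3,5-diisopropoxyphenyl)pent-4-yn-1-ol F9. Hydrogenation gives 5-(3,5-diisopropoxyphenyl)pentan-1-ol F10, and iodination with I2, PPh3 and imidazole gives 10.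

## Further compounds

F1 | step 8 | [5-(3,5-diisopropoxyphenyl)pentyl]zinc iodide | CC(C)Oc1cc(OC(C)C)cc(CCCCC[Zn]I)c1
F2 | step 8 | 2-chloro-5-[5-(3,5-diisopropoxyphenyl)pentyl]thiophene | CC(C)Oc1cc(OC(C)C)cc(CCCCCc2ccc(Cl)s2)c1
F3 | step 8 | [5-(3-isopropoxy-5-methoxyphenyl)pentyl]zinc iodide | COc1cc(OC(C)C)cc(CCCCC[Zn]I)c1
F4 | step 9 | [9-(3,5-diisopropoxyphenyl)nona-1,3-diyn-1-yl]trimethylsilane | C[Si](C)(C)C#CC#CCCCCCc1cc(OC(C)C)cc(OC(C)C)c1
F5 | step 9 | 1-[14-(3,5-diisopropoxyphenyl)tetradeca-6,8-diyn-1-yl]-3-isopropoxy-5-methoxybenzene | COc1cc(OC(C)C)cc(CCCCCC#CC#CCCCCCc2cc(OC(C)C)cc(OC(C)C)c2)c1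
F6 | step 10 | 5,5'-(tetradecane-1,14-diyl)bis(benzene-1,3-diol) | Oc1cc(O)cc(CCCCCCCCCCCCCCc2cc(O)cc(O)c2)c1
F7 | step 3 | 5-(3-isopropoxy-5-methoxyphenyl)pent-4-yn-1-ol | COc1cc(OC(C)C)cc(C#CCCCO)c1
F8 | step 3 | 5-(3-isopropoxy-5-methoxyphenyl)pentan-1-ol | COc1cc(OC(C)C)cc(CCCCCO)c1
F9 | step 6 | 5-(3,5-diisopropoxyphenyl)pent-4-yn-1-ol | CC(C)Oc1cc(OC(C)C)cc(C#CCCCO)c1
F10 | step 6 | 5-(3,5-diisopropoxyphenyl)pentan-1-ol | CC(C)Oc1cc(OC(C)C)cc(CCCCCO)c1
A1 | alternative 1 | methyl 2-[14-(3,5-bis(benzyloxy)phenyl)tetradecyl]-4,6-dihydroxybenzoate | COC(=O)c1c(O)cc(O)cc1CCCCCCCCCCCCCCc1cc(OCc2ccccc2)cc(OCc2ccccc2)c1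
A2 | alternative 1 | methyl 21-[3,5-bis(benzyloxy)phenyl]-3,5,7-trioxohenicosanoate | COC(=O)CC(=O)CC(=O)CC(=O)CCCCCCCCCCCCCCc1cc(OCc2ccccc2)cc(OCc2ccccc2)c1
A3 | alternative 1 | 15-[3,5-bis(benzyloxy)phenyl]-N-methoxy-N-methylpentadecanamide | CON(C)C(=O)CCCCCCCCCCCCCCc1cc(OCc2ccccc2)cc(OCc2ccccc2)c1
A4 | alternative 1 | methyl 3,5-dioxohexanoate | COC(=O)CC(=O)CC(C)=O
A5 | alternative 2 | methyl 6-[14-(3-benzyloxy-5-methoxyphenyl)tetradecyl]-2,4-dioxocyclohexane-1-carboxylate (racemic) | COC(=O)C1C(=O)CC(=O)CC1CCCCCCCCCCCCCCc1cc(OC)cc(OCc2ccccc2)c1
A6 | alternative 2 | (E)-18-(3-benzyloxy-5-methoxyphenyl)octadec-3-en-2-one | CC(=O)/C=C/CCCCCCCCCCCCCCc1cc(OC)cc(OCc2ccccc2)c1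
A7 | alternative 2 | dimethyl malonate | COC(=O)CC(=O)OC
A8 | alternative 3 | 3-[14-(3,5-bis(benzyloxy)phenyl)tetradecyl]-5-methoxyphenol | COc1cc(O)cc(CCCCCCCCCCCCCCc2cc(OCc3ccccc3)cc(OCc3ccccc3)c2)c1
A9 | alternative 3 | 3-[14-(3,5-bis(benzyloxy)phenyl)tetradecyl]cyclobut-2-en-1-one | O=C1C=C(CCCCCCCCCCCCCCc2cc(OCc3ccccc3)cc(OCc3ccccc3)c2)C1
A10 | alternative 3 | methoxyacetylene | COC#C
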